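The pyrrole ring is disconnected at its N1–C5 bond. N1, C2 and the exocyclic formyl carbon map onto the nitrogen, α-carbon and β-carbon of serine. C3 comes from the serinal carbonyl, and C4, C5 and the nineteen-carbon chain come from a terminal alkyne whose substituted carbon becomes C5. In one operation cationic monovalent gold makes the carbamate nitrogen add to that carbon (5-endo-dig) and the ring carbinol leaves as water, so the aromatic ring forms while the Z,Z,Z-triene stays untouched. The precursor is an N-Boc 2-amino-alk-4-yn-3-ol with a primary TBS ether; both its sp3 stereocentres vanish, so carbinol epimers are carried together.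

Key step: step 7

Remark: because both stereocentres of the cyclisation precursor become sp2 ring carbons, the (S)-serinal is chosen only for its availability and the carbinol epimers are not separated.
Remark: the silyl ether is cleaved with pyridine-buffered HF, not a basic fluoride source, because a free alkoxide beside an N-Boc pyrrole invites N-to-O transfer of the Boc group.
Remark: all skipped-triene intermediates should be handled under argon, in degassed solvents and away from light.

Step 1
Reactants: 1 (11Z,14Z,17Z)-icosa-11,14,17-trienoic acid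
Product: 2 (11Z,14Z,17Z)-icosa-11,14,17-trien-1-ol
Conditions: LiAlH4, THF, 0 °C to rt; then H2O
Reagents that add atoms: none
Why: Hydride reduction of a carboxylic acid with LiAlH4 proceeds through the carboxylate salt to the primary alcohol and leaves isolated, non-conjugated Z-alkenes untouched.

Step 2
Reactants: 2 (11Z,14Z,17Z)-icosa-11,14,17-trien-1-ol
Product: 3 (11Z,14Z,17Z)-icosa-11,14,17-trienal
Conditions: DMP, CH2Cl2, 0 °C to rt; used crude
Reagents that add atoms: none
Why: Dess–Martin oxidation takes the primary alcohol to the aldehyde under metal-free, nearly neutral conditions that neither over-oxidise it nor isomerise the skipped triene.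

Step 3
Reactants: 3 (11Z,14Z,17Z)-icosa-11,14,17-trienal; 4 dimethyl (1-diazo-2-oxopropyl)phosphonate
Product: 5 (12Z,15Z,18Z)-henicosa-12,15,18-trien-1-yne
Conditions: K2CO3, MeOH, 0 °C to rt
Reagents that add atoms: none
Why: In this Ohira–Bestmann (Seyferth–Gilbert) homologation, methanolysis of 4 releases the diazomethylphosphonate anion, whose olefination of the aldehyde, loss of N2 and 1,2-hydrogen shift give the terminal alkyne under base mild enough for an enolisable aldehyde and a skipped triene.

Step 4
Reactants: 5 (12Z,15Z,18Z)-henicosa-12,15,18-trien-1-yne; 6 tert-butyl (4S)-4-formyl-2,2-dimethyl-1,3-oxazolidine-3-carboxylate (N-Boc-N,O-isopropylidene-L-serinal)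
Product: 8 tert-butyl (4S)-4-[(13Z,16Z,19Z)-1-hydroxydocosa-13,16,19-trien-2-yn-1-yl]-2,2-dimethyl-1,3-oxazolidine-3-carboxylate (mixture of carbinol epimers), via lithium acetylide 7 (not isolated)
Conditions: n-BuLi, THF, −78 °C; then 6, −78 to −20 °C; then aq. NH4Cl
Reagents that add atoms: none
Why: The alkyne C–H is by far the most acidic site of 5, and 1,2-addition of the resulting lithium acetylide to this non-enolising serinal is a standard carbonyl addition; the new carbinol centre is set without control (Felkin–Anh attack should favour the anti epimer), which does not matter because step 7 destroys it.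

Step 5
Reactants: 8 tert-butyl (4S)-4-[(13Z,16Z,19Z)-1-hydroxydocosa-13,16,19-trien-2-yn-1-yl]-2,2-dimethyl-1,3-oxazolidine-3-carboxylate
Product: 9 tert-butyl N-[(2S,15Z,18Z,21Z)-1,3-dihydroxytetracosa-15,18,21-trien-4-yn-2-yl]carbamate (mixture of carbinol epimers)
Conditions: p-TsOH·H2O (cat.), MeOH, rt
Reagents that add atoms: none
Why: Acid-catalysed transketalisation in methanol opens the N,O-isopropylidene aminal much faster than it cleaves the Boc carbamate, the usual unmasking of serinal–acetylide adducts.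

Step 6
Reactants: 9 tert-butyl N-[(2S,15Z,18Z,21Z)-1,3-dihydroxytetracosa-15,18,21-trien-4-yn-2-yl]carbamate
Product: 10 tert-butyl N-[(2S,15Z,18Z,21Z)-1-(tert-butyldimethylsilyloxy)-3-hydroxytetracosa-15,18,21-trien-4-yn-2-yl]carbamate (mixture of carbinol epimers)
Conditions: TBSCl, imidazole, CH2Cl2, 0 °C
Reagents that add atoms: tert-butyldimethylsilyl chloride (TBSCl), CC(C)(C)[Si](C)(C)Cl
Why: Silylation with TBSCl and imidazole at 0 °C is strongly selective for the unhindered primary hydroxyl over the secondary propargylic hydroxyl and the carbamate N–H.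

Step 7
Reactants: 10 tert-butyl N-[(2S,15Z,18Z,21Z)-1-(tert-butyldimethylsilyloxy)-3-hydroxytetracosa-15,18,21-trien-4-yn-2-yl]carbamate
Product: 12 tert-butyl 2-[(tert-butyldimethylsilyl)oxymethyl]-5-[(10Z,13Z,16Z)-nonadeca-10,13,16-trien-1-yl]-1H-pyrrole-1-carboxylate, via hydroxypyrroline 11 (not isolated)
Conditions: Ph3PAuCl (2 mol%), AgOTf (2 mol%), 4 Å MS, THF, 0 °C to rt, dark
Reagents that add atoms: none
Why: AgOTf abstracts chloride from Ph3PAuCl to give cationic Ph3PAu+ (monovalent gold), which coordinates the C4≡C5 alkyne of 10; the carbamate nitrogen adds anti to gold at the distal carbon C5, protodeauration of the alkenyl–AuPPh3 species gives hydroxypyrroline 11, and loss of the C3 hydroxyl with the C2 hydrogen as water aromatises 11 to 12. The closest known reaction type is the gold- or silver-catalysed dehydrative cyclisation of N-carbamate and N-sulfonyl 1-amino-alk-3-yn-2-ols to pyrroles, an alkyne hydroamination followed by aromatising dehydration. The one ring formed, the pyrrole, closes in the 5-endo-dig mode through the new N1–C5 bond. No stereocentre is created, and C2 and C3 of 10 both become sp2 ring carbons, so the epimer mixture converges on a single product. The step needs nitrogen and not oxygen to attack, and the alkyne and not an alkene to be activated: the primary oxygen is blocked as its TBS ether, the C3 hydroxyl could only close a three- or four-membered ring, attack by the Boc carbonyl oxygen would be a 6-exo-dig closure that cannot end in an aromatic ring, and the three isolated Z-alkenes bind soft cationic gold far more weakly than the alkyne.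

Step 8
Reactants: 12 tert-butyl 2-[(tert-butyldimethylsilyl)oxymethyl]-5-[(10Z,13Z,16Z)-nonadeca-10,13,16-trien-1-yl]-1H-pyrrole-1-carboxylate
Product: 13 tert-butyl 2-(hydroxymethyl)-5-[(10Z,13Z,16Z)-nonadeca-10,13,16-trien-1-yl]-1H-pyrrole-1-carboxylate
Conditions: HF·pyridine, pyridine, THF, 0 °C to rt
Reagents that add atoms: none
Why: Fluoride-mediated desilylation with buffered HF cleaves the primary TBS ether without ever forming a free alkoxide, which suppresses N-to-O transfer of the neighbouring Boc group, and the carbamate and the alkenes are inert to the reagent.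

Step 9
Reactants: 13 tert-butyl 2-(hydroxymethyl)-5-[(10Z,13Z,16Z)-nonadeca-10,13,16-trien-1-yl]-1H-pyrrole-1-carboxylate
Product: 14 tert-butyl 2-formyl-5-[(10Z,13Z,16Z)-nonadeca-10,13,16-trien-1-yl]-1H-pyrrole-1-carboxylate
Conditions: MnO2 (activated, excess), CH2Cl2, rt
Reagents that add atoms: none
Why: MnO2 oxidises the benzylic-type pyrrol-2-ylmethanol selectively on its surface, stops at the aldehyde and does not touch isolated alkenes.

Step 10
Reactants: 14 tert-butyl 2-formyl-5-[(10Z,13Z,16Z)-nonadeca-10,13,16-trien-1-yl]-1H-pyrrole-1-carboxylate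
Product: 15 Mycalazal 20, 5-[(10Z,13Z,16Z)-nonadeca-10,13,16-trien-1-yl]-1H-pyrrole-2-carbaldehyde
Conditions: K2CO3 (cat.), MeOH, rt
Reagents that add atoms: none
Why: With the 2-formyl group in place the N-Boc pyrrole is an activated carbamate, so base-catalysed methanolysis (transacylation to methoxide with the stabilised pyrrolide as leaving group) removes the Boc group at room temperature without affecting the aldehyde or the triene.

Compound list
1 | (11Z,14Z,17Z)-icosa-11,14,17-trienoic acid | CC/C=C\C/C=C\C/C=C\CCCCCCCCCC(=O)O | starting material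
2 | (11Z,14Z,17Z)-icosa-11,14,17-trien-1-ol | CC/C=C\C/C=C\C/C=C\CCCCCCCCCCO | intermediate
3 | (11Z,14Z,17Z)-icosa-11,14,17-trienal | CC/C=C\C/C=C\C/C=C\CCCCCCCCCC=O | intermediate
4 | dimethyl (1-diazo-2-oxopropyl)phosphonate | COP(=O)(OC)C(=[N+]=[N-])C(C)=O | starting material
5 | (12Z,15Z,18Z)-henicosa-12,15,18-trien-1-yne | CC/C=C\C/C=C\C/C=C\CCCCCCCCCC#C | intermediate
6 | tert-butyl (4S)-4-formyl-2,2-dimethyl-1,3-oxazolidine-3-carboxylate (N-Boc-N,O-isopropylidene-L-serinal) | CC(C)(C)OC(=O)N1[C@@H](COC1(C)C)C=O | starting material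
7 | [(12Z,15Z,18Z)-henicosa-12,15,18-trien-1-yn-1-yl]lithium | CC/C=C\C/C=C\C/C=C\CCCCCCCCCC#C[Li] | intermediate
8 | tert-butyl (4S)-4-[(13Z,16Z,19Z)-1-hydroxydocosa-13,16,19-trien-2-yn-1-yl]-2,2-dimethyl-1,3-oxazolidine-3-carboxylate, carbinol epimers | CC/C=C\C/C=C\C/C=C\CCCCCCCCCC#CC(O)[C@@H]1COC(C)(C)N1C(=O)OC(C)(C)C | intermediate
9 | tert-butyl N-[(2S,15Z,18Z,21Z)-1,3-dihydroxytetracosa-15,18,21-trien-4-yn-2-yl]carbamate, carbinol epimers | CC/C=C\C/C=C\C/C=C\CCCCCCCCCC#CC(O)[C@H](CO)NC(=O)OC(C)(C)C | intermediate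
10 | tert-butyl N-[(2S,15Z,18Z,21Z)-1-(tert-butyldimethylsilyloxy)-3-hydroxytetracosa-15,18,21-trien-4-yn-2-yl]carbamate, carbinol epimers | CC/C=C\C/C=C\C/C=C\CCCCCCCCCC#CC(O)[C@H](CO[Si](C)(C)C(C)(C)C)NC(=O)OC(C)(C)C | intermediate
11 | tert-butyl (2S)-2-[(tert-butyldimethylsilyl)oxymethyl]-3-hydroxy-5-[(10Z,13Z,16Z)-nonadeca-10,13,16-trien-1-yl]-2,3-dihydro-1H-pyrrole-1-carboxylate, C3 epimers | CC/C=C\C/C=C\C/C=C\CCCCCCCCCC1=CC(O)[C@H](CO[Si](C)(C)C(C)(C)C)N1C(=O)OC(C)(C)C | intermediate
12 | tert-butyl 2-[(tert-butyldimethylsilyl)oxymethyl]-5-[(10Z,13Z,16Z)-nonadeca-10,13,16-trien-1-yl]-1H-pyrrole-1-carboxylate | CC/C=C\C/C=C\C/C=C\CCCCCCCCCc1ccc(CO[Si](C)(C)C(C)(C)C)n1C(=O)OC(C)(C)C | intermediate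
13 | tert-butyl 2-(hydroxymethyl)-5-[(10Z,13Z,16Z)-nonadeca-10,13,16-trien-1-yl]-1H-pyrrole-1-carboxylate | CC/C=C\C/C=C\C/C=C\CCCCCCCCCc1ccc(CO)n1C(=O)OC(C)(C)C | intermediate
14 | tert-butyl 2-formyl-5-[(10Z,13Z,16Z)-nonadeca-10,13,16-trien-1-yl]-1H-pyrrole-1-carboxylate | CC/C=C\C/C=C\C/C=C\CCCCCCCCCc1ccc(C=O)n1C(=O)OC(C)(C)C | intermediate
15 | Mycalazal 20, 5-[(10Z,13Z,16Z)-nonadeca-10,13,16-trien-1-yl]-1H-pyrrole-2-carbaldehyde | CC/C=C\C/C=C\C/C=C\CCCCCCCCCc1ccc(C=O)[nH]1 | target

Total step count: 10. Longest linear sequence: 10 steps, from acid 1 to target 15; compounds 4 and 6 are bought.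

Steps most likely to fail

1. Step 7, the gold-catalysed ring closure. The Boc carbonyl oxygen may attack the activated alkyne with loss of isobutene, the propargylic carbinol may rearrange in a Meyer–Schuster sense, or adventitious TfOH may strip the silyl ether or isomerise the alkenes. The fallback builds the pyrrole by a Paal–Knorr condensation instead; it sets out from aldehyde 3 and comes back to the route at target 15. Addition of [2-(1,3-dioxolan-2-yl)ethyl]magnesium bromide (from 2-(2-bromoethyl)-1,3-dioxolane and Mg in THF) to 3 should give (13Z,16Z,19Z)-1-(1,3-dioxolan-2-yl)docosa-13,16,19-trien-3-ol F1. DMP oxidation should then give (13Z,16Z,19Z)-1-(1,3-dioxolan-2-yl)docosa-13,16,19-trien-3-one F2. Warming F2 with NH4OAc in aqueous AcOH should unmask the aldehyde and close 2-[(10Z,13Z,16Z)-nonadeca-10,13,16-trien-1-yl]-1H-pyrrole F3. Vilsmeier–Haack formylation (POCl3, DMF, 0 °C; then aq. NaOAc) at the free α-position of F3 should give 15.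

2. Step 8, the desilylation. The Boc group may migrate from nitrogen to the freed primary oxygen or close to a cyclic carbamate, and the pyrrolylmethyl position may ionise under acid. The fallback removes the carbamate before the hydroxyl is freed; it sets out from 12 and comes back at target 15. NaOMe in MeOH/THF should cleave the N-Boc group to give 2-[(tert-butyldimethylsilyl)oxymethyl]-5-[(10Z,13Z,16Z)-nonadeca-10,13,16-trien-1-yl]-1H-pyrrole F4. TBAF in THF should then give {5-[(10Z,13Z,16Z)-nonadeca-10,13,16-trien-1-yl]-1H-pyrrol-2-yl}methanol F5, which has no acyl group left to migrate and is used at once. MnO2 in CH2Cl2 should oxidise F5 directly to 15.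

3. Step 5, the acid-mediated opening of the N,O-acetonide. The Boc group may be lost alongside, the propargylic carbinol may undergo methanolysis, or the opening may stall. The fallback avoids the acetonide altogether through an ynone; it sets out from alkyne 5 (as its lithium acetylide 7) and comes back at 10. Commercial N-Boc-L-serine N-methoxy-N-methylamide is silylated (TBSCl, imidazole) to tert-butyl N-[(2S)-3-(tert-butyldimethylsilyloxy)-1-[methoxy(methyl)amino]-1-oxopropan-2-yl]carbamate F6. Its N–H is deprotonated with i-PrMgCl, and acetylide 7 is added to give tert-butyl N-[(2S,15Z,18Z,21Z)-1-(tert-butyldimethylsilyloxy)-3-oxotetracosa-15,18,21-trien-4-yn-2-yl]carbamate F7. Luche reduction (NaBH4, CeCl3·7H2O, MeOH, −20 °C) of F7 should give 10 as the epimer mixture.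

Further compounds
F1 | step 7 | (13Z,16Z,19Z)-1-(1,3-dioxolan-2-yl)docosa-13,16,19-trien-3-ol | CC/C=C\C/C=C\C/C=C\CCCCCCCCCC(O)CCC1OCCO1
F2 | step 7 | (13Z,16Z,19Z)-1-(1,3-dioxolan-2-yl)docosa-13,16,19-trien-3-one | CC/C=C\C/C=C\C/C=C\CCCCCCCCCC(=O)CCC1OCCO1
F3 | step 7 | 2-[(10Z,13Z,16Z)-nonadeca-10,13,16-trien-1-yl]-1H-pyrrole | CC/C=C\C/C=C\C/C=C\CCCCCCCCCc1ccc[nH]1
F4 | step 8 | 2-[(tert-butyldimethylsilyl)oxymethyl]-5-[(10Z,13Z,16Z)-nonadeca-10,13,16-trien-1-yl]-1H-pyrrole | CC/C=C\C/C=C\C/C=C\CCCCCCCCCc1ccc(CO[Si](C)(C)C(C)(C)C)[nH]1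
F5 | step 8 | {5-[(10Z,13Z,16Z)-nonadeca-10,13,16-trien-1-yl]-1H-pyrrol-2-yl}methanol | CC/C=C\C/C=C\C/C=C\CCCCCCCCCc1ccc(CO)[nH]1
F6 | step 5 | tert-butyl N-[(2S)-3-(tert-butyldimethylsilyloxy)-1-[methoxy(methyl)amino]-1-oxopropan-2-yl]carbamate | CON(C)C(=O)[C@H](CO[Si](C)(C)C(C)(C)C)NC(=O)OC(C)(C)C
F7 | step 5 | tert-butyl N-[(2S,15Z,18Z,21Z)-1-(tert-butyldimethylsilyloxy)-3-oxotetracosa-15,18,21-trien-4-yn-2-yl]carbamate | CC/C=C\C/C=C\C/C=C\CCCCCCCCCC#CC(=O)[C@H](CO[Si](C)(C)C(C)(C)C)NC(=O)OC(C)(C)C
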